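**Retrosynthetic overview**
- The target is the penta-O-benzyl ether of itself minus five benzyl groups: global hydrogenolysis is the last step.
- The flavanone pyranone ring (the only stereogenic ring) is closed last, at O1–C2, by a catalytic asymmetric intramolecular oxa-Michael addition of a 2'-hydroxy-α-aryl chalcone; C3 settles trans by enol protonation.
- The α-aryl chalcone comes from a Knoevenagel condensation of a deoxybenzoin with 4-benzyloxybenzaldehyde, followed by unmasking of the 2'-OH.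
- The deoxybenzoin is the fragment union: Pd-catalysed α-arylation of a MOM/benzyl-protected phloroacetophenone with a 3'-bromoflavone.
- The bromoflavone ring is formed first (Claisen–Schmidt chalcone, then I2/DMSO oxidative cyclisation).

Assumption: the target SMILES is read as the 2,3-trans flavanone with C2 = S and C3 = R; which cinchona pseudo-enantiomer gives the 2S series in step 11 is not known for this substrate class and is fixed by a pilot run with a CD check.

**Fragment A: protected phloroacetophenone**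

Step 1
Reactants: 1 1-(2,4,6-trihydroxyphenyl)ethan-1-one
Product: 2 1-[2,4-bis(benzyloxy)-6-hydroxyphenyl]ethan-1-one
Conditions: BnBr (2.05 equiv), K2CO3 (2.2 equiv), DMF, 0 °C to rt
Reagents that add atoms: benzyl bromide, BrCc1ccccc1
Why: Williamson etherification stops after two benzylations because the last ortho-OH is held in a strong hydrogen bond to the acetyl carbonyl.

Step 2
Reactants: 2 1-[2,4-bis(benzyloxy)-6-hydroxyphenyl]ethan-1-one
Product: 3 1-[2,4-bis(benzyloxy)-6-(methoxymethoxy)phenyl]ethan-1-one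
Conditions: NaH (1.1 equiv), THF/DMF, 0 °C; MOMCl (1.2 equiv), 0 °C to rt
Reagents that add atoms: chloromethyl methyl ether, COCCl
Why: O-alkylation of the sodium phenoxide (MOM protection) masks the acidic chelated phenol so that the methyl ketone can serve as an enolate partner, and MOM can later be removed without touching benzyl ethers.

**Fragment B: bromoflavone**

Step 3
Reactants: 4 1-(2,6-dihydroxy-4-methoxyphenyl)ethan-1-one
Product: 5 1-[2-(benzyloxy)-6-hydroxy-4-methoxyphenyl]ethan-1-one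
Conditions: BnBr (1.05 equiv), K2CO3 (1.1 equiv), acetone, reflux
Reagents that add atoms: benzyl bromide, BrCc1ccccc1
Why: Williamson etherification is mono-selective because the remaining ortho-OH becomes strongly chelated to the carbonyl after the first alkylation.

Step 4
Reactants: 6 3-bromo-4-hydroxybenzaldehyde
Product: 7 4-(benzyloxy)-3-bromobenzaldehyde
Conditions: BnBr (1.1 equiv), K2CO3 (1.5 equiv), DMF, rt
Reagents that add atoms: benzyl bromide, BrCc1ccccc1
Why: Simple Williamson etherification of an acidic para-formyl phenol.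

Step 5
Reactants: 5 1-[2-(benzyloxy)-6-hydroxy-4-methoxyphenyl]ethan-1-one; 7 4-(benzyloxy)-3-bromobenzaldehyde
Product: 8 (2E)-1-[2-(benzyloxy)-6-hydroxy-4-methoxyphenyl]-3-[4-(benzyloxy)-3-bromophenyl]prop-2-en-1-one
Conditions: 50% aq KOH, EtOH/THF, rt, 24–48 h; then dilute HCl
Reagents that add atoms: none
Why: Claisen–Schmidt (crossed aldol) condensation of a methyl ketone with a non-enolisable aldehyde gives the E-enone by E1cB dehydration.

Step 6
Reactants: 8 (2E)-1-[2-(benzyloxy)-6-hydroxy-4-methoxyphenyl]-3-[4-(benzyloxy)-3-bromophenyl]prop-2-en-1-one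
Product: 10 5-(benzyloxy)-2-[4-(benzyloxy)-3-bromophenyl]-7-methoxy-4H-chromen-4-one, via racemic flavanone 9 (not isolated)
Conditions: I2 (10 mol%), DMSO, 130 °C, 1–2 h; aq Na2S2O3 work-up
Reagents that add atoms: none
Why: Oxidative cyclisation of a 2'-hydroxychalcone: oxa-Michael closure to the flavanone, then iodine-mediated dehydrogenation with DMSO re-oxidising HI, so no stereocentre remains.

**Fragment union and endgame**

Step 7
Reactants: 3 1-[2,4-bis(benzyloxy)-6-(methoxymethoxy)phenyl]ethan-1-one (1.3 equiv); 10 5-(benzyloxy)-2-[4-(benzyloxy)-3-bromophenyl]-7-methoxy-4H-chromen-4-one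
Product: 11 5-(benzyloxy)-2-[4-(benzyloxy)-3-{2-[2,4-bis(benzyloxy)-6-(methoxymethoxy)phenyl]-2-oxoethyl}phenyl]-7-methoxy-4H-chromen-4-one
Conditions: Pd2(dba)3 (2.5 mol%), Xantphos (6 mol%), K3PO4 (2.5 equiv), toluene, 95 °C
Reagents that add atoms: none
Why: Pd-catalysed ketone α-arylation (Buchwald–Hartwig enolate arylation) with a mild phosphate base spares the flavone, and the ortho-benzyloxy group on the aryl bromide plus the wide-bite-angle ligand favour mono-arylation.

Step 8
Reactants: 12 4-hydroxybenzaldehyde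
Product: 13 4-(benzyloxy)benzaldehyde
Conditions: BnBr (1.1 equiv), K2CO3 (1.5 equiv), DMF, rt
Reagents that add atoms: benzyl bromide, BrCc1ccccc1
Why: Williamson etherification of an acidic phenol.

Step 9
Reactants: 11 the deoxybenzoin from step 7; 13 4-(benzyloxy)benzaldehyde (1.5 equiv)
Product: 14 5-(benzyloxy)-2-{4-(benzyloxy)-3-[(1E)-1-[4-(benzyloxy)phenyl]-3-[2,4-bis(benzyloxy)-6-(methoxymethoxy)phenyl]-3-oxoprop-1-en-2-yl]phenyl}-7-methoxy-4H-chromen-4-one
Conditions: piperidine (0.3 equiv), AcOH (0.3 equiv), toluene, reflux, Dean–Stark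
Reagents that add atoms: none
Why: Knoevenagel condensation of the doubly activated benzylic methylene with the piperidine-derived iminium of the aldehyde gives the α-aryl enone, expected mainly as the E isomer (aroyl trans to the β-aryl).

Step 10
Reactants: 14 the MOM-protected α-aryl chalcone
Product: 15 5-(benzyloxy)-2-{4-(benzyloxy)-3-[(1E)-1-[4-(benzyloxy)phenyl]-3-[2,4-bis(benzyloxy)-6-hydroxyphenyl]-3-oxoprop-1-en-2-yl]phenyl}-7-methoxy-4H-chromen-4-one
Conditions: 2 M HCl in MeOH/THF, 40 °C, stopped at full conversion; chromatography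
Reagents that add atoms: none
Why: Acid-catalysed acetal methanolysis removes MOM while benzyl ethers and the flavone are inert, and acid-catalysed ring closure of the chelated 2'-hydroxychalcone is slow enough that any racemic chromanone can be removed by chromatography.

Step 11
Reactants: 15 the 2'-hydroxy-α-aryl chalcone
Product: 17 (2S,3R)-5,7-bis(benzyloxy)-3-{2-(benzyloxy)-5-[5-(benzyloxy)-7-methoxy-4-oxo-4H-chromen-2-yl]phenyl}-2-[4-(benzyloxy)phenyl]-2,3-dihydro-4H-chromen-4-one, via enol tautomer 16 (not isolated)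
Conditions: 9-amino(9-deoxy)-epi-cinchona 3,5-bis(trifluoromethyl)phenyl thiourea (10–20 mol%, pseudo-enantiomer giving the 2S series), toluene, −20 °C to rt; silica filtration; recrystallisation to raise ee
Reagents that add atoms: none
Why: In this 6-endo-trig intramolecular oxa-Michael addition the thiourea binds the enone carbonyl and the quinuclidine delivers the phenol to one face of Cβ, setting C2 as S, and enol 16 is then protonated and equilibrated at the acidic C3 to the diequatorial 2,3-trans isomer, fixing C3 as R.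

Step 12
Reactants: 17 the penta-O-benzyl (2S,3R)-flavanone–flavone
Product: 18 (2S,3R)-5,7-dihydroxy-3-[2-hydroxy-5-(5-hydroxy-7-methoxy-4-oxo-4H-chromen-2-yl)phenyl]-2-(4-hydroxyphenyl)-2,3-dihydro-4H-chromen-4-one
Conditions: H2 (1 atm), 10% Pd/C, THF/MeOH, rt, stopped when uptake ends
Reagents that add atoms: none
Why: Neutral catalytic hydrogenolysis cleaves all five benzyl ethers without base, so neither stereocentre can epimerise through ring opening, and the flavone C=C and the 7-OMe group are not reduced under these mild conditions.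

**Compound list**
1 | 1-(2,4,6-trihydroxyphenyl)ethan-1-one (phloroacetophenone) | CC(=O)c1c(O)cc(O)cc1O | starting material
2 | 1-[2,4-bis(benzyloxy)-6-hydroxyphenyl]ethan-1-one | CC(=O)c1c(O)cc(OCc2ccccc2)cc1OCc1ccccc1 | intermediate
3 | 1-[2,4-bis(benzyloxy)-6-(methoxymethoxy)phenyl]ethan-1-one | CC(=O)c1c(OCOC)cc(OCc2ccccc2)cc1OCc1ccccc1 | intermediate
4 | 1-(2,6-dihydroxy-4-methoxyphenyl)ethan-1-one | CC(=O)c1c(O)cc(OC)cc1O | starting material
5 | 1-[2-(benzyloxy)-6-hydroxy-4-methoxyphenyl]ethan-1-one | CC(=O)c1c(O)cc(OC)cc1OCc1ccccc1 | intermediate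
6 | 3-bromo-4-hydroxybenzaldehyde | O=Cc1ccc(O)c(Br)c1 | starting material
7 | 4-(benzyloxy)-3-bromobenzaldehyde | O=Cc1ccc(OCc2ccccc2)c(Br)c1 | intermediate
8 | (2E)-1-[2-(benzyloxy)-6-hydroxy-4-methoxyphenyl]-3-[4-(benzyloxy)-3-bromophenyl]prop-2-en-1-one | COc1cc(O)c(C(=O)/C=C/c2ccc(OCc3ccccc3)c(Br)c2)c(OCc2ccccc2)c1 | intermediate
9 | racemic 5-(benzyloxy)-2-[4-(benzyloxy)-3-bromophenyl]-7-methoxy-2,3-dihydro-4H-chromen-4-one (not isolated) | COc1cc(OCc2ccccc2)c2c(c1)OC(c1ccc(OCc3ccccc3)c(Br)c1)CC2=O | intermediate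
10 | 5-(benzyloxy)-2-[4-(benzyloxy)-3-bromophenyl]-7-methoxy-4H-chromen-4-one | COc1cc(OCc2ccccc2)c2c(=O)cc(-c3ccc(OCc4ccccc4)c(Br)c3)oc2c1 | intermediate
11 | 5-(benzyloxy)-2-[4-(benzyloxy)-3-{2-[2,4-bis(benzyloxy)-6-(methoxymethoxy)phenyl]-2-oxoethyl}phenyl]-7-methoxy-4H-chromen-4-one | COc1cc(OCc2ccccc2)c2c(=O)cc(-c3ccc(OCc4ccccc4)c(CC(=O)c4c(OCOC)cc(OCc5ccccc5)cc4OCc4ccccc4)c3)oc2c1 | intermediate
12 | 4-hydroxybenzaldehyde | O=Cc1ccc(O)cc1 | starting material
13 | 4-(benzyloxy)benzaldehyde | O=Cc1ccc(OCc2ccccc2)cc1 | intermediate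
14 | 5-(benzyloxy)-2-{4-(benzyloxy)-3-[(1E)-1-[4-(benzyloxy)phenyl]-3-[2,4-bis(benzyloxy)-6-(methoxymethoxy)phenyl]-3-oxoprop-1-en-2-yl]phenyl}-7-methoxy-4H-chromen-4-one | O=C(c1c(OCOC)cc(OCc2ccccc2)cc1OCc1ccccc1)/C(=C/c1ccc(OCc2ccccc2)cc1)c1cc(-c2cc(=O)c3c(OCc4ccccc4)cc(OC)cc3o2)ccc1OCc1ccccc1 | intermediate
15 | 5-(benzyloxy)-2-{4-(benzyloxy)-3-[(1E)-1-[4-(benzyloxy)phenyl]-3-[2,4-bis(benzyloxy)-6-hydroxyphenyl]-3-oxoprop-1-en-2-yl]phenyl}-7-methoxy-4H-chromen-4-one | O=C(c1c(O)cc(OCc2ccccc2)cc1OCc1ccccc1)/C(=C/c1ccc(OCc2ccccc2)cc1)c1cc(-c2cc(=O)c3c(OCc4ccccc4)cc(OC)cc3o2)ccc1OCc1ccccc1 | intermediate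
16 | 5,7-bis(benzyloxy)-3-{2-(benzyloxy)-5-[5-(benzyloxy)-7-methoxy-4-oxo-4H-chromen-2-yl]phenyl}-2-[4-(benzyloxy)phenyl]-2H-chromen-4-ol; enol of 17, same spatial arrangement at C2 (formally 2R because the CIP ranking changes), not isolated | COc1cc(OCc2ccccc2)c2c(=O)cc(-c3ccc(OCc4ccccc4)c(C4=C(O)c5c(OCc6ccccc6)cc(OCc6ccccc6)cc5O[C@@H]4c4ccc(OCc5ccccc5)cc4)c3)oc2c1 | intermediate
17 | (2S,3R)-5,7-bis(benzyloxy)-3-{2-(benzyloxy)-5-[5-(benzyloxy)-7-methoxy-4-oxo-4H-chromen-2-yl]phenyl}-2-[4-(benzyloxy)phenyl]-2,3-dihydro-4H-chromen-4-one | COc1cc(OCc2ccccc2)c2c(=O)cc(-c3ccc(OCc4ccccc4)c([C@H]4C(=O)c5c(OCc6ccccc6)cc(OCc6ccccc6)cc5O[C@@H]4c4ccc(OCc5ccccc5)cc4)c3)oc2c1 | intermediate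
18 | (2S,3R)-5,7-dihydroxy-3-[2-hydroxy-5-(5-hydroxy-7-methoxy-4-oxo-4H-chromen-2-yl)phenyl]-2-(4-hydroxyphenyl)-2,3-dihydro-4H-chromen-4-one | COc1cc(O)c2c(=O)cc(-c3ccc(O)c([C@H]4C(=O)c5c(O)cc(O)cc5O[C@@H]4c4ccc(O)cc4)c3)oc2c1 | target

**Step count**
Total steps: 12.
Longest linear sequence: 8 steps (steps 3, 5, 6, 7, 9, 10, 11, 12; from 4 to 18). The parallel branches are steps 1–2, step 4 and step 8.

**Steps most likely to fail, with fallbacks**

Step 7 (α-arylation). The ketone is hindered, and the enolate could add to the flavone or arylate twice. The fallback sets out from ketone 3 and returns at 11. Ketone 3 is converted with LiHMDS and TMSCl (THF, −78 °C) into the trimethylsilyl enol ether F1. F1 is then coupled with bromoflavone 10 without added base (Pd(OAc)2/P(t-Bu)3, Bu3SnF, toluene, 85 °C), the tin enolate formed in situ doing the transmetalation, to give deoxybenzoin 11.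

Step 9 (Knoevenagel). The methylene is crowded and the aldehyde is electron-rich, so the amine-catalysed condensation may stall. The fallback sets out from 11 and returns at 14. Deoxybenzoin 11 is deprotonated with LiHMDS (1.05 equiv, THF, −78 °C) and the lithium enolate is added to aldehyde 13, with an AcOH quench at −78 °C, to give the β-hydroxy ketone F2 as a diastereomer mixture. Mesylation (MsCl, Et3N, CH2Cl2, 0 °C) and DBU-induced E1cB elimination at rt then give enone 14.

Step 11 (asymmetric oxa-Michael). Enantioselectivity on an α-aryl chalcone is uncertain, and reversible ring opening can erode ee. The fallback sets out from 15 and returns at 17. Chalcone 15 is cyclised with an achiral base (NaOAc, EtOH/THF, reflux) to the racemic trans-chromanone, a 1:1 mixture of 17 and its (2R,3S)-enantiomer F3. Preparative chiral SFC (amylose tris(3,5-dimethylphenylcarbamate) phase, CO2/MeOH) delivers 17. F3 is recycled by DBU-mediated ring opening and re-closure back to the racemate.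

**Further compounds**
F1 | step 7 | {1-[2,4-bis(benzyloxy)-6-(methoxymethoxy)phenyl]ethenyl}oxy(trimethyl)silane | C=C(O[Si](C)(C)C)c1c(OCOC)cc(OCc2ccccc2)cc1OCc1ccccc1
F2 | step 9 | 5-(benzyloxy)-2-[4-(benzyloxy)-3-{1-[4-(benzyloxy)phenyl]-3-[2,4-bis(benzyloxy)-6-(methoxymethoxy)phenyl]-1-hydroxy-3-oxopropan-2-yl}phenyl]-7-methoxy-4H-chromen-4-one (diastereomer mixture) | O=C(c1c(OCOC)cc(OCc2ccccc2)cc1OCc1ccccc1)C(C(O)c1ccc(OCc2ccccc2)cc1)c1cc(-c2cc(=O)c3c(OCc4ccccc4)cc(OC)cc3o2)ccc1OCc1ccccc1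
F3 | step 11 | (2R,3S)-5,7-bis(benzyloxy)-3-{2-(benzyloxy)-5-[5-(benzyloxy)-7-methoxy-4-oxo-4H-chromen-2-yl]phenyl}-2-[4-(benzyloxy)phenyl]-2,3-dihydro-4H-chromen-4-one | COc1cc(OCc2ccccc2)c2c(=O)cc(-c3ccc(OCc4ccccc4)c([C@@H]4C(=O)c5c(OCc6ccccc6)cc(OCc6ccccc6)cc5O[C@H]4c4ccc(OCc5ccccc5)cc4)c3)oc2c1
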